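(The numbers in the tables were computed with constants of no real substance.)

Run each substrate on its own clock: minus the natural log of the fraction of its charge still there.

| flask | left-handed substrate | right-handed substrate | gas | precatalyst | remark | time |
|---|---|---|---|---|---|---|
| blue | 0.076 M | 0.076 M | 7.9 mM (held) | 5.5 mM | run made earlier |  |
| red | 0.076 M | 0.076 M | 7.9 mM (held) | 22 mM | run made earlier |  |
| flask | 0.076 M | 0.076 M | 7.9 mM (held) | 11 mM |  | 5.0 h |

| run | time / h | left-handed product / % | right-handed product / % |
|---|---|---|---|
| blue | 0.667 | 6.7 | 2.5 |
| blue | 2.00 | 18.6 | 7.2 |
| blue | 3.00 | 23.6 | 8.2 |
| blue | 5.00 | 34.2 | 16.0 |
| red | 0.417 | 7.4 | 2.1 |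
| red | 1.00 | 18.8 | 4.7 |
| red | 2.00 | 31.9 | 12.6 |
| red | 5.00 | 49.4 | 32.1 |

(scatter of a reading: 1 percentage point)

- excess of left-handed product over right-handed product in the product at 15 min
- excess of left-handed product over right-handed product in the product at 5.0 h
- part of the left-handed substrate and right-handed substrate charged together that has reacted at 5.0 h

- free catalyst is single-handed; left-handed substrate and right-handed substrate are mirror images of each other, charged as a racemate, each of them at the stated concentration
- at the start none of reagent is dissolved
- candidate steps: reagent + free catalyst + left-handed substrate -> free catalyst + left-handed product; gas <-> reagent; precatalyst <-> free catalyst; reagent + free catalyst -> spent catalyst; reagent + free catalyst + right-handed substrate -> free catalyst + right-handed product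
- an excess is below zero if the other one leads

Both product steps take the same reagent and free catalyst, each with its own substrate. The ratio of the two clocks therefore stays put while those two change. Blue at 5.00 h and red at 2.00 h, pooled, give me a reading s = 3.21, the selectivity factor, left clock over right clock.

I solve two extreme versions of the flask. With the clocks near their start, the products form in the ratio s:

early excess = (s − 1)/(s + 1) = 52.5%

With both substrates used up, the equal charges give equal products and the excess vanishes. The real flask lies between, and the left-handed substrate thins first.

At 15 min it sits near the first end. Red, with twice the precatalyst of the flask, reads a left clock of 0.160 at the later 0.417 h. So I take the early excess for that time.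

For 5.0 h I need a clock. Red's left reading leaves 1.20% of that charge, which is lost in the scatter, so I use the right clocks. The flask's precatalyst charge is the geometric middle of the charges of the two runs, so I take the geometric middle of their clocks:

right clock = √(0.386 × 1.03) = 0.629

left clock = s × right clock = 2.02

fractions left: 13.3% and 53.3%

reacted 66.7%, excess 30.0%

The forecast gives 53%, 32% and 66%, with the ground “The substrates compete for the same catalyst”.

The flask gives 54.9%, 32.2% and 66.3%.

    reagent + free catalyst + left-handed substrate → free catalyst + left-handed product (k = 290 /M²/min)
    gas ⇌ reagent, rate k2*(csat - [reagent]) (kL = 0.140 /min)
    precatalyst ⇌ free catalyst (K = 0.820, k = 0.0500 /min)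
    reagent + free catalyst → spent catalyst (k = 0.200 /M/min)
    reagent + free catalyst + right-handed substrate → free catalyst + right-handed product (k = 83.0 /M²/min)

At the end the flask keeps less of its left-handed substrate than of its right-handed one, 12% against 55% of each charge. Through s, the flask's left figure gives a right rest of 52.2%. A neighbour flask with 0.0066 M of precatalyst keeps 26% of its left-handed substrate. There s gives 65.7% for the right-handed one, and that neighbour flask keeps 68% of the two together charged in the amount told for its right-handed substrate's own charge.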